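## Retrosynthetic overview

- The only ring (the δ-lactone) is formed last, by allylic C–O bond formation at the pyranone C6 carbon (the single stereocentre), in an enantioselective Pd-catalysed diene carbo-acyloxylation joining a (Z)-β-iodoacrylic acid and a 2-(acetoxymethyl)-1,3-diene.
- The diene comes from a 1,1-dibromoalkene by two stereospecific cross-couplings (vinyl trans to the chain, then CH2OAc cis); the dibromoalkene comes from the aldehyde made by chemoselective ozonolysis of neryl acetate, which supplies the (Z)-allylic alcohol end.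
- The iodo acid comes from propargyl alcohol and homoprenylmagnesium bromide (anti-carbomagnesiation, then iodinolysis), followed by oxidation.
- OH/OAc differentiation needs no protecting group: the C1 acetate of neryl acetate is removed before the second acetate is brought in as an intact AcOCH2 unit.

The phosphoramidite is used as the enantiomer that delivers the (R)-lactone in step 8.

## Route

Step 1
Reactants: 1 neryl acetate [(2Z)-3,7-dimethylocta-2,6-dien-1-yl acetate]
Product: 3 (2Z)-3-methyl-6-oxohex-2-en-1-yl acetate, via secondary ozonide 2 (not isolated)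
Conditions: O3 (1.0 equiv, Sudan III end-point), CH2Cl2, −78 °C; then Me2S, −78 °C→rt
Reagents that add atoms: ozone, [O-][O+]=O
Why: Chemoselective ozonolysis: the electron-rich distal trisubstituted alkene reacts much faster than the 2,3-alkene deactivated by the allylic acetate, and Me2S reduces ozonide 2 to the aldehyde; no stereocentre is formed and the 2Z alkene is untouched.

Step 2
Reactants: 3 (2Z)-3-methyl-6-oxohex-2-en-1-yl acetate
Product: 4 (2Z)-7,7-dibromo-3-methylhepta-2,6-dien-1-yl acetate
Conditions: CBr4, PPh3, Zn, CH2Cl2, 0 °C→rt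
Reagents that add atoms: carbon tetrabromide, BrC(Br)(Br)Br
Why: Ramirez (Corey–Fuchs-type) dibromo-olefination with Ph3P=CBr2 under neutral conditions converts the aldehyde to the 1,1-dibromoalkene and leaves the allylic acetate alone.

Step 3
Reactants: 4 (2Z)-7,7-dibromo-3-methylhepta-2,6-dien-1-yl acetate
Product: 5 (2Z)-7,7-dibromo-3-methylhepta-2,6-dien-1-ol
Conditions: K2CO3 (cat.), MeOH, 0 °C→rt
Reagents that add atoms: none
Why: Base-catalysed transesterification (methanolysis) frees the C1 alcohol now, so that the only acetate later present is the one introduced on the other CH2O group.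

Step 4
Reactants: 5 (2Z)-7,7-dibromo-3-methylhepta-2,6-dien-1-ol
Product: 6 (2Z,6Z)-7-bromo-3-methylnona-2,6,8-trien-1-ol
Conditions: tributyl(vinyl)stannane (1.05 equiv), Pd2(dba)3 (2.5 mol %), tri(2-furyl)phosphine, toluene, 100 °C
Reagents that add atoms: tributyl(vinyl)stannane, C=C[Sn](CCCC)(CCCC)CCCC
Why: Trans-selective Stille coupling of a 1,1-dibromoalkene: oxidative addition occurs at the less hindered C–Br bond trans to the alkyl chain, so the vinyl group enters trans and the remaining bromide is cis (Z); toluene with furylphosphine suppresses HBr loss to the enyne.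

Step 5
Reactants: 6 (2Z,6Z)-7-bromo-3-methylnona-2,6,8-trien-1-ol
Product: 7 (2Z,6Z)-2-ethenyl-8-hydroxy-6-methylocta-2,6-dien-1-yl acetate
Conditions: BrCH2OAc, Zn (TMSCl-activated), THF, 15 °C (3 equiv of zinc reagent); then 6, Pd(OAc)2 (4 mol %), SPhos (8 mol %), THF, 25→40 °C
Reagents that add atoms: bromomethyl acetate (used as its zinc reagent), CC(=O)OCBr
Why: Negishi coupling of the remaining alkenyl bromide goes with retention, placing CH2OAc cis to the chain and fixing the trisubstituted alkene geometry of the target; the weakly basic α-acyloxyalkylzinc reagent tolerates the free alcohol when used in excess.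

Step 6
Reactants: 8 prop-2-yn-1-ol; 9 5-bromo-2-methylpent-2-ene
Product: 12 (2Z)-2-(iodomethylidene)-6-methylhept-5-en-1-ol, via homoprenylmagnesium bromide 10 (not isolated), via alkenylmagnesium alkoxide 11 (not isolated)
Conditions: 9, Mg, THF; then 8 (0.4 equiv), CuI (10 mol %), THF, 0 °C→reflux; then I2, −20→0 °C; aq NH4Cl/Na2S2O3
Reagents that add atoms: iodine, II
Why: Copper-catalysed anti-carbomagnesiation of the propargylic alkoxide (Duboudin-type) delivers the alkyl group to C2 and magnesium to C3 in a five-membered chelate, so iodinolysis gives the alkenyl iodide with iodine cis to CH2OH.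

Step 7
Reactants: 12 (2Z)-2-(iodomethylidene)-6-methylhept-5-en-1-ol
Product: 14 (2Z)-2-(iodomethylidene)-6-methylhept-5-enoic acid, via iodoenal 13 (not isolated)
Conditions: TEMPO (10 mol %), PhI(OAc)2, CH2Cl2, rt; then NaClO2, NaH2PO4, 2-methylbut-2-ene, t-BuOH/H2O, 0 °C→rt (one pot)
Reagents that add atoms: sodium chlorite, [Na+].[O-]Cl=O
Why: TEMPO/PhI(OAc)2 oxidation gives enal 13 and Pinnick oxidation (scavenger protects the trisubstituted alkene) gives the acid without touching the alkenyl iodide or its geometry.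

Step 8
Reactants: 7 (2Z,6Z)-2-ethenyl-8-hydroxy-6-methylocta-2,6-dien-1-yl acetate; 14 (2Z)-2-(iodomethylidene)-6-methylhept-5-enoic acid
Product: 15 [(2E,6Z)-8-hydroxy-6-methyl-2-[(2R)-5-(4-methylpent-3-en-1-yl)-6-oxo-3,6-dihydro-2H-pyran-2-yl]octa-2,6-dien-1-yl] acetate (target)
Conditions: 7 (1.0 equiv), 14 (1.3 equiv), Pd2(dba)3 (2.5 mol %), the appropriate enantiomer of BINOL N,N-bis(1-phenylethyl)phosphoramidite (6 mol %; diastereomer with unlike BINOL and amine configurations), Ag2CO3 (0.6 equiv), toluene, 50 °C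
Reagents that add atoms: none
Why: Proposed new method: enantioselective Pd(0)-catalysed [4+2] carbo-acyloxylation of a 1,3-diene by a (Z)-β-iodoacrylic acid. Oxidative addition gives an alkenyl–Pd species held as a κ2(C,O) carboxylate chelate once Ag+ removes iodide. The unsubstituted diene terminus inserts regioselectively (C–C at CH2), on the face chosen by the chiral monodentate phosphoramidite, which leaves cis sites for chelate and diene. The resulting syn-η3-allyl–Pd is closed at its near terminus by the bound carboxylate (allylic C–O reductive elimination, six- over eight-membered ring). This C–O bond formation makes the ring and the (R)-stereocentre, and the alkene geometry is kept because ring closure is faster than syn/anti exchange. The closest known reaction types are the Larock heteroannulation of 1,3-dienes by o-iodobenzoic acids and the asymmetric Pd-catalysed carboamination/carboetherification of dienes with aryl iodides; it has not been shown enantioselectively for β-iodoacrylic acids giving δ-lactones.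

## Compound list

1 | neryl acetate, (2Z)-3,7-dimethylocta-2,6-dien-1-yl acetate | CC(C)=CCC/C(C)=C\COC(C)=O | starting material
2 | secondary ozonide, (2Z)-5-(5,5-dimethyl-1,2,4-trioxolan-3-yl)-3-methylpent-2-en-1-yl acetate | CC(=O)OC/C=C(C)\CCC1OOC(C)(C)O1 | intermediate
3 | (2Z)-3-methyl-6-oxohex-2-en-1-yl acetate | CC(=O)OC/C=C(C)\CCC=O | intermediate
4 | (2Z)-7,7-dibromo-3-methylhepta-2,6-dien-1-yl acetate | CC(=O)OC/C=C(C)\CCC=C(Br)Br | intermediate
5 | (2Z)-7,7-dibromo-3-methylhepta-2,6-dien-1-ol | OC/C=C(C)\CCC=C(Br)Br | intermediate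
6 | (2Z,6Z)-7-bromo-3-methylnona-2,6,8-trien-1-ol | OC/C=C(C)\CC/C=C(Br)/C=C | intermediate
7 | (2Z,6Z)-2-ethenyl-8-hydroxy-6-methylocta-2,6-dien-1-yl acetate | OC/C=C(C)\CC/C=C(COC(C)=O)/C=C | intermediate
8 | prop-2-yn-1-ol | C#CCO | starting material
9 | 5-bromo-2-methylpent-2-ene | CC(C)=CCCBr | starting material
10 | homoprenylmagnesium bromide, (4-methylpent-3-en-1-yl)magnesium bromide | CC(C)=CCC[Mg]Br | intermediate
11 | alkenylmagnesium alkoxide, bromomagnesium (2Z)-3-(bromomagnesio)-2-(4-methylpent-3-en-1-yl)prop-2-en-1-olate | Br[Mg]OC/C(=C\[Mg]Br)CCC=C(C)C | intermediate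
12 | (2Z)-2-(iodomethylidene)-6-methylhept-5-en-1-ol | OC/C(=C\I)CCC=C(C)C | intermediate
13 | iodoenal, (2Z)-2-(iodomethylidene)-6-methylhept-5-enal | O=C/C(=C\I)CCC=C(C)C | intermediate
14 | (2Z)-2-(iodomethylidene)-6-methylhept-5-enoic acid | OC(=O)/C(=C\I)CCC=C(C)C | intermediate
15 | [(2E,6Z)-8-hydroxy-6-methyl-2-[(2R)-5-(4-methylpent-3-en-1-yl)-6-oxo-3,6-dihydro-2H-pyran-2-yl]octa-2,6-dien-1-yl] acetate | CC(=O)OC/C(=C\CC/C(C)=C\CO)[C@H]1CC=C(CCC=C(C)C)C(=O)O1 | target

## Step count and risks

Total step count: 8. Longest linear sequence: 6 (steps 1–5, then 8).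

Steps most likely to fail:

1. Step 8 (the new annulation). The risks are poor turnover, Pd(0) ionisation of the allylic acetate or of the product lactone, and insufficient ee. The fallback uses known chemistry, sets out from aldehyde 3 and comes back at target 15.
 - Wittig homologation of 3 with (triphenylphosphoranylidene)acetaldehyde gives (2Z,6E)-3-methyl-8-oxoocta-2,6-dien-1-yl acetate F1.
 - α-Iodination (I2, pyridine) gives (2Z,6Z)-7-iodo-3-methyl-8-oxoocta-2,6-dien-1-yl acetate F2.
 - Brown allylboration with (+)-B-allyldiisopinocampheylborane sets the carbinol centre by reagent control and gives (2Z,6Z,8R)-8-hydroxy-7-iodo-3-methylundeca-2,6,10-trien-1-yl acetate F3.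
 - Separately, 10 and 8 are combined as in step 6 but quenched with NH4Cl to give 6-methyl-2-methylidenehept-5-en-1-ol F4, which is oxidised as in step 7 to 6-methyl-2-methylidenehept-5-enoic acid F5.
 - Steglich esterification of F3 with F5 gives (2Z,6Z,8R)-1-acetoxy-7-iodo-3-methylundeca-2,6,10-trien-8-yl 6-methyl-2-methylidenehept-5-enoate F6.
 - Ring-closing metathesis (Grubbs II) closes the lactone to [(2Z,6Z)-7-iodo-3-methyl-7-[(2R)-5-(4-methylpent-3-en-1-yl)-6-oxo-3,6-dihydro-2H-pyran-2-yl]hepta-2,6-dien-1-yl] acetate F7.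
 - Lipase (CAL-B, pH 7 buffer) removes the primary acetate to give (6R)-6-[(1Z,5Z)-7-hydroxy-1-iodo-5-methylhepta-1,5-dien-1-yl]-3-(4-methylpent-3-en-1-yl)-5,6-dihydro-2H-pyran-2-one F8.
 - Stille coupling with (acetoxymethyl)tributylstannane replaces iodide by CH2OAc with retention and gives 15.

2. Step 5 (Negishi acetoxymethylation). The risks are sluggish coupling at the hindered bromide, protonation of the zinc reagent by the free alcohol, and Pd attack on the new allylic acetate. The fallback sets out from 6 and comes back at 7.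
 - Silylation (TBSCl, imidazole) gives tert-butyl{[(2Z,6Z)-7-bromo-3-methylnona-2,6,8-trien-1-yl]oxy}dimethylsilane F9.
 - Stille hydroxymethylation with (tributylstannyl)methanol gives (2Z,6Z)-8-{[tert-butyl(dimethyl)silyl]oxy}-2-ethenyl-6-methylocta-2,6-dien-1-ol F10.
 - Acetylation (Ac2O, pyridine) gives (2Z,6Z)-8-{[tert-butyl(dimethyl)silyl]oxy}-2-ethenyl-6-methylocta-2,6-dien-1-yl acetate F11.
 - HF·pyridine removes the silyl ether to give 7.

3. Step 1 (selective ozonolysis). The risk is over-cleavage of the 2,3-alkene. The fallback sets out from 1 and comes back at 3: mCPBA epoxidises only the distal alkene to give (2Z)-5-(3,3-dimethyloxiran-2-yl)-3-methylpent-2-en-1-yl acetate F12, and periodic acid (THF/H2O) cleaves the epoxide to 3.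

## Further compounds

F1 | step 8 | (2Z,6E)-3-methyl-8-oxoocta-2,6-dien-1-yl acetate | CC(=O)OC/C=C(C)\CC/C=C/C=O
F2 | step 8 | (2Z,6Z)-7-iodo-3-methyl-8-oxoocta-2,6-dien-1-yl acetate | CC(=O)OC/C=C(C)\CC/C=C(I)/C=O
F3 | step 8 | (2Z,6Z,8R)-8-hydroxy-7-iodo-3-methylundeca-2,6,10-trien-1-yl acetate | C=CC[C@@H](O)/C(I)=C/CC/C(C)=C\COC(C)=O
F4 | step 8 | 6-methyl-2-methylidenehept-5-en-1-ol | OCC(=C)CCC=C(C)C
F5 | step 8 | 6-methyl-2-methylidenehept-5-enoic acid | OC(=O)C(=C)CCC=C(C)C
F6 | step 8 | (2Z,6Z,8R)-1-acetoxy-7-iodo-3-methylundeca-2,6,10-trien-8-yl 6-methyl-2-methylidenehept-5-enoate | C=CC[C@@H](OC(=O)C(=C)CCC=C(C)C)/C(I)=C/CC/C(C)=C\COC(C)=O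
F7 | step 8 | [(2Z,6Z)-7-iodo-3-methyl-7-[(2R)-5-(4-methylpent-3-en-1-yl)-6-oxo-3,6-dihydro-2H-pyran-2-yl]hepta-2,6-dien-1-yl] acetate | CC(=O)OC/C=C(C)\CC/C=C(I)/[C@H]1CC=C(CCC=C(C)C)C(=O)O1
F8 | step 8 | (6R)-6-[(1Z,5Z)-7-hydroxy-1-iodo-5-methylhepta-1,5-dien-1-yl]-3-(4-methylpent-3-en-1-yl)-5,6-dihydro-2H-pyran-2-one | OC/C=C(C)\CC/C=C(I)/[C@H]1CC=C(CCC=C(C)C)C(=O)O1
F9 | step 5 | tert-butyl{[(2Z,6Z)-7-bromo-3-methylnona-2,6,8-trien-1-yl]oxy}dimethylsilane | CC(C)(C)[Si](C)(C)OC/C=C(C)\CC/C=C(Br)/C=C
F10 | step 5 | (2Z,6Z)-8-{[tert-butyl(dimethyl)silyl]oxy}-2-ethenyl-6-methylocta-2,6-dien-1-ol | CC(C)(C)[Si](C)(C)OC/C=C(C)\CC/C=C(CO)/C=C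
F11 | step 5 | (2Z,6Z)-8-{[tert-butyl(dimethyl)silyl]oxy}-2-ethenyl-6-methylocta-2,6-dien-1-yl acetate | CC(C)(C)[Si](C)(C)OC/C=C(C)\CC/C=C(COC(C)=O)/C=C
F12 | step 1 | (2Z)-5-(3,3-dimethyloxiran-2-yl)-3-methylpent-2-en-1-yl acetate | CC(=O)OC/C=C(C)\CCC1OC1(C)C
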